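**Retrosynthetic overview**

1. Locants (lignan numbering): C8 carries the acetate, C7 and C9 are its ArCH and CH2 neighbours, primed atoms belong to the other half; ring A = O–C7'–C8'–C8–C9, ring B = O–C7–C8–C8'–C9'.
2. Enabling feature: in ring A the benzylic C7' is at the aldehyde level and C8' is alpha to the oxygenated C8, while C9–C8–C8'–C9' is a 2-oxobutane-1,4-diol; both terminal oxygens can therefore sit on C7' as a seven-membered cyclic acetal, which makes C7'–C8' an acetal/enol (aldol-type) bond.
3. Ring A is formed first: the seven-membered 1,3-dioxepine enol silane contracts by two atoms (C9' and its oxygen leave the ring) to a tetrahydrofuran-3-one, setting C7' and C8'.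
4. Ring B is formed second: a Norrish–Yang closure of C7–C8 from the C9' benzyl-type ether of that ketone delivers the C8 carbinol and C7 together; O-acetylation and debenzylation finish.
5. Both aryl carbons come from O-benzylvanillin, the four-carbon core from (Z)-but-2-ene-1,4-diol.

Key step: step 5

Remark: the sense of induction of the chiral acid in step 5 cannot be fixed in advance; the route is written for the catalyst enantiomer that gives (5R)-10, and its antipode is equally accessible.

**Route**

Step 1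
Reactants: 1 4-(benzyloxy)-3-methoxybenzaldehyde; 2 (Z)-but-2-ene-1,4-diol
Product: 3 2-[4-(benzyloxy)-3-methoxyphenyl]-4,7-dihydro-1,3-dioxepine
Conditions: TsOH·H2O (cat.), toluene, reflux, Dean–Stark; Et3N quench
Reagents that add atoms: none
Why: Acid-catalysed acetalisation with azeotropic removal of water; the Z-alkene holds the two hydroxyls within reach, so the seven-membered acetal closes readily, and the product is achiral.

Step 2
Reactants: 3 2-[4-(benzyloxy)-3-methoxyphenyl]-4,7-dihydro-1,3-dioxepine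
Product: 5 2-[4-(benzyloxy)-3-methoxyphenyl]-1,3-dioxepan-5-ol, via B-alkyl-9-BBN adduct 4 (not isolated)
Conditions: 9-BBN, THF, 0 to 50 °C; then NaOH (aq.), H2O2, 0 °C to rt
Reagents that add atoms: hydrogen peroxide, OO
Why: Hydroboration–oxidation of a symmetrical cis-alkene whose two carbons are equivalent gives a single constitution; the carbinol configuration is irrelevant because it is oxidised next, and the acetal tolerates the basic peroxide.

Step 3
Reactants: 5 2-[4-(benzyloxy)-3-methoxyphenyl]-1,3-dioxepan-5-ol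
Product: 6 2-[4-(benzyloxy)-3-methoxyphenyl]-1,3-dioxepan-5-one
Conditions: Dess–Martin periodinane, pyridine, CH2Cl2, 0 °C to rt
Reagents that add atoms: none
Why: Dess–Martin oxidation under pyridine buffering gives the ketone without acid that would open the electron-rich aryl acetal.

Step 4
Reactants: 6 2-[4-(benzyloxy)-3-methoxyphenyl]-1,3-dioxepan-5-one
Product: 8 {[2-[4-(benzyloxy)-3-methoxyphenyl]-4,7-dihydro-1,3-dioxepin-5-yl]oxy}triethylsilane, via lithium enolate 7 (not isolated)
Conditions: TESCl, then LiN(iPr)2, THF, −78 °C (in situ quench); Et3N-buffered work-up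
Reagents that add atoms: chlorotriethylsilane (TESCl), CC[Si](Cl)(CC)CC
Why: Kinetic deprotonation of an alpha-alkoxy ketone by the hindered lithium amide should take the alpha' CH2 (C6) rather than the oxygen-flanked C4–H, and the silyl chloride already present traps the enolate on oxygen before the beta-acetal oxygen can be lost (regioselective silyl enol ether formation).

Step 5
Reactants: 8 {[2-[4-(benzyloxy)-3-methoxyphenyl]-4,7-dihydro-1,3-dioxepin-5-yl]oxy}triethylsilane
Product: 10 (4S,5R)-5-[4-(benzyloxy)-3-methoxyphenyl]-4-{[(triethylsilyl)oxy]methyl}dihydrofuran-3(2H)-one, via oxocarbenium ion 9 (not isolated)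
Conditions: (S,S)-IDPi (imidodiphosphorimidate Brønsted acid with 3,3'-aryl BINOL units and N-triflyl groups, 2 mol%), toluene, −60 to −40 °C; Et3N quench
Reagents that add atoms: none
Why: Proposed new method: the acid is silylated by a little of 8, and the silylium–IDPi pair ionises the acetal at the C2–O1 bond (O1 is the oxygen on the allylic CH2), giving the aryl-stabilised oxocarbenium ion 9 paired with the chiral anion; its own enol silane carbon C6 captures it in an intramolecular Mukaiyama aldol (net 1,3 O-to-C shift of the benzylic carbon), and the silyl group returns to the anion to turn the catalyst over. The closest known reactions are the Petasis–Ferrier rearrangement of 4-alkylidene-1,3-dioxolanes to tetrahydrofuran-3-ones (the same oxocarbenium/enolate pair), the Lewis acid 1,3-ring contraction of 4,5-dihydro-1,3-dioxepines to tetrahydrofuran-3-carbaldehydes, and IDPi-catalysed Mukaiyama aldol additions and additions to oxocarbenium ions. Ring A closes by a 5-(enolendo)-endo-trig attack of the enol carbon on the oxocarbenium carbon, the mode that operates in the five-ring Petasis–Ferrier case. C5 (C7') is set by the face of the planar cation that the confined chiral anion leaves open, and C4 (C8'), alpha to the new ketone, should settle trans to the aryl group under thermodynamic control. The step needs ionisation of the right acetal bond and C-capture: ionisation at the other oxygen could only close an oxetane and is reversible, the electron-rich aryl group makes acetal ionisation far easier than loss of the allylic oxygen, and because the acetal stereocentre is erased in 9 both enantiomers of racemic 8 converge on one product.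

Step 6
Reactants: 10 (4S,5R)-5-[4-(benzyloxy)-3-methoxyphenyl]-4-{[(triethylsilyl)oxy]methyl}dihydrofuran-3(2H)-one; 1 4-(benzyloxy)-3-methoxybenzaldehyde
Product: 11 (4S,5R)-5-[4-(benzyloxy)-3-methoxyphenyl]-4-({[4-(benzyloxy)-3-methoxyphenyl]methoxy}methyl)dihydrofuran-3(2H)-one
Conditions: Et3SiH, BiBr3 (5 mol%), MeCN, 0 °C
Reagents that add atoms: none
Why: Reductive etherification of a silyl ether with an aldehyde exchanges the silyl group for the second aryl-CH2 group under acidic, base-free conditions, which avoids the beta-elimination and retro-aldol loss that alkoxide alkylation of a 4-(oxymethyl) ketone would invite; the aldehyde should react faster than the ketone.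

Step 7
Reactants: 11 (4S,5R)-5-[4-(benzyloxy)-3-methoxyphenyl]-4-({[4-(benzyloxy)-3-methoxyphenyl]methoxy}methyl)dihydrofuran-3(2H)-one
Product: 13 (1R,3aR,4S,6aS)-1,4-bis[4-(benzyloxy)-3-methoxyphenyl]tetrahydro-1H,3H-furo[3,4-c]furan-3a(4H)-ol, via 1,5-biradical 12 (not isolated)
Conditions: hν (medium-pressure Hg lamp, Pyrex, λ > 300 nm), degassed benzene, 0.01 M, rt
Reagents that add atoms: none
Why: Norrish–Yang photocyclisation of a beta-alkoxy ketone: the excited ketone takes the benzylic delta-hydrogen by 1,6-transfer and the biradical closes C7–C8 on the only face the CH2O arm can reach (cis fusion, hydroxyl on the convex face, C8 = R), while the aryl group of the benzylic radical should turn away from ring A so that C7 is exo (S).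

Step 8
Reactants: 13 (1R,3aR,4S,6aS)-1,4-bis[4-(benzyloxy)-3-methoxyphenyl]tetrahydro-1H,3H-furo[3,4-c]furan-3a(4H)-ol
Product: 14 (1R,3aR,4S,6aS)-1,4-bis[4-(benzyloxy)-3-methoxyphenyl]tetrahydro-1H,3H-furo[3,4-c]furan-3a(4H)-yl acetate
Conditions: Ac2O, DMAP, Et3N, CH2Cl2, 40 °C
Reagents that add atoms: acetic anhydride (Ac2O), CC(=O)OC(C)=O
Why: DMAP-catalysed acylation is the standard way to esterify a hindered tertiary alcohol; it is the only free hydroxyl, and the basic conditions leave the benzylic ethers and all stereocentres untouched.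

Step 9
Reactants: 14 (1R,3aR,4S,6aS)-1,4-bis[4-(benzyloxy)-3-methoxyphenyl]tetrahydro-1H,3H-furo[3,4-c]furan-3a(4H)-yl acetate
Product: 15 (1R,3aR,4S,6aS)-1,4-bis(4-hydroxy-3-methoxyphenyl)tetrahydro-1H,3H-furo[3,4-c]furan-3a(4H)-yl acetate
Conditions: H2 (1 atm), Pd/C (10%), EtOAc, rt, stopped after uptake of two equivalents
Reagents that add atoms: none
Why: Hydrogenolysis of the two aryl benzyl ethers over Pd/C in a non-acidic solvent should be faster than cleavage of the dialkyl benzylic C–O bonds of the furofuran and does not touch the tertiary acetate.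

**Compound list**

1 | 4-(benzyloxy)-3-methoxybenzaldehyde | COc1cc(C=O)ccc1OCc1ccccc1 | starting material
2 | (Z)-but-2-ene-1,4-diol | OC/C=C\CO | starting material
3 | 2-[4-(benzyloxy)-3-methoxyphenyl]-4,7-dihydro-1,3-dioxepine | COc1cc(C2OC/C=C\CO2)ccc1OCc1ccccc1 | intermediate
4 | 9-{2-[4-(benzyloxy)-3-methoxyphenyl]-1,3-dioxepan-5-yl}-9-borabicyclo[3.3.1]nonane | COc1cc(C2OCCC(B3C4CCCC3CCC4)CO2)ccc1OCc1ccccc1 | intermediate (not isolated)
5 | 2-[4-(benzyloxy)-3-methoxyphenyl]-1,3-dioxepan-5-ol (racemic diastereomer mixture) | COc1cc(C2OCCC(O)CO2)ccc1OCc1ccccc1 | intermediate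
6 | 2-[4-(benzyloxy)-3-methoxyphenyl]-1,3-dioxepan-5-one (racemic) | COc1cc(C2OCCC(=O)CO2)ccc1OCc1ccccc1 | intermediate
7 | lithium 2-[4-(benzyloxy)-3-methoxyphenyl]-4,7-dihydro-1,3-dioxepin-5-olate | COc1cc(C2OCC=C([O-])CO2)ccc1OCc1ccccc1.[Li+] | intermediate (not isolated)
8 | {[2-[4-(benzyloxy)-3-methoxyphenyl]-4,7-dihydro-1,3-dioxepin-5-yl]oxy}triethylsilane (racemic) | COc1cc(C2OCC=C(O[Si](CC)(CC)CC)CO2)ccc1OCc1ccccc1 | intermediate
9 | [4-(benzyloxy)-3-methoxybenzylidene][2,4-bis(triethylsilyloxy)but-2-en-1-yl]oxonium, ion pair with the IDPi anion | COc1cc(C=[O+]CC(O[Si](CC)(CC)CC)=CCO[Si](CC)(CC)CC)ccc1OCc1ccccc1 | intermediate (not isolated)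
10 | (4S,5R)-5-[4-(benzyloxy)-3-methoxyphenyl]-4-{[(triethylsilyl)oxy]methyl}dihydrofuran-3(2H)-one | COc1cc([C@@H]2OCC(=O)[C@H]2CO[Si](CC)(CC)CC)ccc1OCc1ccccc1 | intermediate
11 | (4S,5R)-5-[4-(benzyloxy)-3-methoxyphenyl]-4-({[4-(benzyloxy)-3-methoxyphenyl]methoxy}methyl)dihydrofuran-3(2H)-one | COc1cc([C@@H]2OCC(=O)[C@H]2COCc2ccc(OCc3ccccc3)c(OC)c2)ccc1OCc1ccccc1 | intermediate
12 | 1,5-biradical from 11 (hydroxy-substituted C8 radical, benzylic C7 radical) | COc1cc([C@@H]2OC[C](O)[C@H]2CO[CH]c2ccc(OCc3ccccc3)c(OC)c2)ccc1OCc1ccccc1 | intermediate (not isolated)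
13 | (1R,3aR,4S,6aS)-1,4-bis[4-(benzyloxy)-3-methoxyphenyl]tetrahydro-1H,3H-furo[3,4-c]furan-3a(4H)-ol | COc1cc([C@@H]2OC[C@@]3(O)[C@H](c4ccc(OCc5ccccc5)c(OC)c4)OC[C@@H]23)ccc1OCc1ccccc1 | intermediate
14 | (1R,3aR,4S,6aS)-1,4-bis[4-(benzyloxy)-3-methoxyphenyl]tetrahydro-1H,3H-furo[3,4-c]furan-3a(4H)-yl acetate | COc1cc([C@@H]2OC[C@@]3(OC(C)=O)[C@H](c4ccc(OCc5ccccc5)c(OC)c4)OC[C@@H]23)ccc1OCc1ccccc1 | intermediate
15 | (1R,3aR,4S,6aS)-1,4-bis(4-hydroxy-3-methoxyphenyl)tetrahydro-1H,3H-furo[3,4-c]furan-3a(4H)-yl acetate | COc1cc([C@@H]2OC[C@@]3(OC(C)=O)[C@H](c4ccc(O)c(OC)c4)OC[C@@H]23)ccc1O | target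

**Totals**

Total step count: 9. Longest linear sequence: 9 steps.

**Steps most likely to fail**

Step 5. The chiral anion may not hold the planar oxocarbenium ion tightly enough (poor facial selectivity), or silylium-induced loss of the allylic acetal oxygen may compete with acetal ionisation. The fallback uses known reactions only, sets out from 1 and returns at 11. Horner–Wadsworth–Emmons olefination of 1 (trimethyl phosphonoacetate, LiCl, DBU) gives methyl (E)-3-[4-(benzyloxy)-3-methoxyphenyl]prop-2-enoate F1. Methyl glycolate and NaH (THF/DMSO) add to it and close the ring (oxa-Michael addition, Dieckmann condensation) to racemic methyl trans-2-[4-(benzyloxy)-3-methoxyphenyl]-4-oxotetrahydrofuran-3-carboxylate F2. Ketalisation (ethane-1,2-diol, TsOH) gives the racemic dioxolane ester F3, and LiAlH4 reduction gives the racemic trans ketal alcohol F4. Lipase-catalysed acylation (Burkholderia cepacia lipase, vinyl acetate) resolves it to [(8R,9S)-8-[4-(benzyloxy)-3-methoxyphenyl]-1,4,7-trioxaspiro[4.4]nonan-9-yl]methanol F5. Williamson etherification (NaH, 4-(benzyloxy)-3-methoxybenzyl bromide) gives the ketal ether F6, and PPTS in aqueous acetone releases ketone 11.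

Step 7. Alpha-cleavage of the excited alpha-alkoxy ketone or return of the hydrogen in the biradical may outrun ring closure, and closure may show poor facial selectivity at the benzylic radical. The fallback sets out from 10 and returns at 13. Wittig olefination of 10 with the ylide from [4-(benzyloxy)-3-methoxybenzyl]triphenylphosphonium bromide and NaN(SiMe3)2 gives the exocyclic benzylidene compound F7 (E/Z mixture). OsO4 (cat.)/NMO dihydroxylation from the face opposite the neighbouring CH2OSiEt3 group gives the diol F8 (C8 as in the target, benzylic carbinol unassigned). HF·pyridine frees the triol F9. BF3·OEt2 (CH2Cl2, −78 °C) then ionises the benzylic carbinol, and the primary hydroxyl closes ring B with the aryl group exo to give 13.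

Step 4. Deprotonation may occur on the oxygen-flanked side, or the lithium enolate may lose the beta-acetal oxygen before it is silylated. The fallback sets out from 3 and returns at 8. NBS in aqueous acetone (NaHCO3) converts 3 into racemic trans-6-bromo-2-[4-(benzyloxy)-3-methoxyphenyl]-1,3-dioxepan-5-ol F10. Dess–Martin periodinane oxidises it to 6-bromo-2-[4-(benzyloxy)-3-methoxyphenyl]-1,3-dioxepan-5-one F11, with bromine on the carbon that must become the enol carbon. Reductive silylation (Zn dust, TESCl, TMEDA, THF) then gives 8 regiospecifically.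

**Further compounds**

F1 | step 5 | methyl (E)-3-[4-(benzyloxy)-3-methoxyphenyl]prop-2-enoate | COC(=O)/C=C/c1ccc(OCc2ccccc2)c(OC)c1
F2 | step 5 | methyl trans-2-[4-(benzyloxy)-3-methoxyphenyl]-4-oxotetrahydrofuran-3-carboxylate (racemic) | COC(=O)C1C(=O)COC1c1ccc(OCc2ccccc2)c(OC)c1
F3 | step 5 | methyl trans-8-[4-(benzyloxy)-3-methoxyphenyl]-1,4,7-trioxaspiro[4.4]nonane-9-carboxylate (racemic) | COC(=O)C1C(c2ccc(OCc3ccccc3)c(OC)c2)OCC12OCCO2
F4 | step 5 | {trans-8-[4-(benzyloxy)-3-methoxyphenyl]-1,4,7-trioxaspiro[4.4]nonan-9-yl}methanol (racemic) | OCC1C(c2ccc(OCc3ccccc3)c(OC)c2)OCC12OCCO2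
F5 | step 5 | [(8R,9S)-8-[4-(benzyloxy)-3-methoxyphenyl]-1,4,7-trioxaspiro[4.4]nonan-9-yl]methanol | COc1cc([C@@H]2OCC3(OCCO3)[C@H]2CO)ccc1OCc1ccccc1
F6 | step 5 | (8R,9S)-8-[4-(benzyloxy)-3-methoxyphenyl]-9-({[4-(benzyloxy)-3-methoxyphenyl]methoxy}methyl)-1,4,7-trioxaspiro[4.4]nonane | COc1cc([C@@H]2OCC3(OCCO3)[C@H]2COCc2ccc(OCc4ccccc4)c(OC)c2)ccc1OCc1ccccc1
F7 | step 7 | (2R,3S)-2-[4-(benzyloxy)-3-methoxyphenyl]-4-[4-(benzyloxy)-3-methoxybenzylidene]-3-{[(triethylsilyl)oxy]methyl}tetrahydrofuran (E/Z mixture) | COc1cc([C@@H]2OCC(=Cc3ccc(OCc4ccccc4)c(OC)c3)[C@H]2CO[Si](CC)(CC)CC)ccc1OCc1ccccc1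
F8 | step 7 | (3R,4S,5R)-5-[4-(benzyloxy)-3-methoxyphenyl]-3-{[4-(benzyloxy)-3-methoxyphenyl](hydroxy)methyl}-4-{[(triethylsilyl)oxy]methyl}tetrahydrofuran-3-ol (benzylic carbinol unassigned) | COc1cc([C@@H]2OC[C@@](O)(C(O)c3ccc(OCc4ccccc4)c(OC)c3)[C@H]2CO[Si](CC)(CC)CC)ccc1OCc1ccccc1
F9 | step 7 | (3R,4S,5R)-5-[4-(benzyloxy)-3-methoxyphenyl]-3-{[4-(benzyloxy)-3-methoxyphenyl](hydroxy)methyl}-4-(hydroxymethyl)tetrahydrofuran-3-ol (benzylic carbinol unassigned) | COc1cc([C@@H]2OC[C@@](O)(C(O)c3ccc(OCc4ccccc4)c(OC)c3)[C@H]2CO)ccc1OCc1ccccc1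
F10 | step 4 | trans-6-bromo-2-[4-(benzyloxy)-3-methoxyphenyl]-1,3-dioxepan-5-ol (racemic) | COc1cc(C2OCC(O)C(Br)CO2)ccc1OCc1ccccc1
F11 | step 4 | 6-bromo-2-[4-(benzyloxy)-3-methoxyphenyl]-1,3-dioxepan-5-one (racemic) | COc1cc(C2OCC(=O)C(Br)CO2)ccc1OCc1ccccc1
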